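Two constants can be had before this flask ends. The first comes from the zeta run, which is this flask followed so far: from 50.0 min to 80.0 min the electrophile falls at 0.00692 min⁻¹, a reading that carries the scatter of its two points.

- zeta: electrophile 17 mM (fed, over 40 min); free base 34 mM; gas 1.4 mM (held); the very flask that is asked about, followed so far
- flask: electrophile 17 mM (fed, over 40 min); free base 34.0 mM; gas 1.4 mM (held); time 6.0 h

zeta run (percent of the electrophile charged)

| time / min | electrophile / % | product / % |
|---|---|---|
| 10.0 | 23.5 | 1.1 |
| 25.0 | 59.9 | 3.7 |
| 50.0 | 83.7 | 18.4 |
| 80.0 | 68.0 | 31.1 |

(scatter of a reading: 1 percentage point)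

- at the start none of the gas is in solution
- percentages count the whole charge, also what has not yet gone in
- the earlier runs do not show how much of nucleophile is bound; that part of a forecast is a guess

* part of the electrophile that has reacted at 6.0 h
* share of the unused nucleophile that is free and not bound as protonated nucleophile, at 6.0 h

The second constant is 8.24%, which I call the fill: the saturation level of the gas as a fraction of the electrophile charged. I take the nucleophile to be the gas once dissolved, and I guess that each reacted electrophile leaves one protonated nucleophile while the gas restores the free level. On that guess, counting turnovers, the unused nucleophile in this flask is one fill free plus c bound, so the free share is fill/(fill + c).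

If the zeta reading holds as a pseudo-first-order constant, this flask keeps 9.78% of its electrophile at 6.0 h. My c is then 90.2%, which is 10.9 fills turned over, and my free share is 8.36%.

The neighbouring flask looks nearly the same, but it takes 43 mM of electrophile, so its fill is 3.26%. A first-order fall at a held constant takes the same fraction whatever the charge, so if the constant holds there too, I expect c close to this flask's. Its free share should be lower, about 3.49%, because its fill is smaller.

The forecast gives c as 80%, from 68% to 91%, and the share as 60%, from 30% to 95%: “That share is a guess”. My c stands higher than its 80%, and my share stands lower than its low end.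

This flask gives c = 90.0% and a free share of 8.31%; at 6.00 h the nucleophile is 8.02% of the electrophile charge and the protonated nucleophile 88.5%.

    electrophile + nucleophile → acid set free + product (k = 0.0890 L mol⁻¹ s⁻¹)
    nucleophile + acid set free ⇌ protonated nucleophile, settled at all times (K = 1.70 × 10⁶ L mol⁻¹)
    acid set free + free base ⇌ salt of the base (K = 19000 L mol⁻¹, k = 0.0930 L mol⁻¹ s⁻¹)
    gas ⇌ nucleophile, rate k4*(csat - [nucleophile]) (kL = 0.0110 s⁻¹)
    acid set free → by-product carried off (k = 0.00160 s⁻¹)
    2 free base → homo dimer (k = 0.00250 L mol⁻¹ s⁻¹)

The neighbouring flask reaches c = 86.0%, so its fill over fill plus c gives 3.65%, and that flask itself gives a free share of 3.40%.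

The readings are calculated on assumed constants, noise included.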